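**Retrosynthetic overview**
- Ring A is opened at C4a–C5 (retro-6π of a dienylketene). This leads back to a (2S)-2-aryl-2,3-dihydro-4H-pyran-4-one that carries a CH(geranyl)–dioxinone arm at C8a.
- Ring C is opened at O1–C8a, giving an acyclic (S)-δ-hydroxy-β-diketone–dioxinone. Both rings close from this compound in one pot. Ring C forms first and fixes O1 next to the geranyl-bearing carbon. Ring A forms second.
- The acyclic chain is cut at C4–C4a (Claisen): dianion of a geranylated keto-dioxinone plus an (S)-β-hydroxy ester.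
- The keto-dioxinone comes from the acetone–diketene adduct, acetyl chloride and geranyl bromide in one pot. The hydroxy ester comes from a catalytic asymmetric acetate Mukaiyama aldol, which sets C2.
- Ring B is bought with the aldehyde.

Assumption: 4-(tert-butyldimethylsilyloxy)benzaldehyde, 1-(tert-butyldimethylsilyloxy)-1-methoxyethene and (E)-geranyl bromide are bought as catalogue items; flavanone numbering (O1, C2 … C8a) is used for the matching atoms of all intermediates.

**Step 1**
Reactants: 1 2,2,6-trimethyl-4H-1,3-dioxin-4-one; 2 acetyl chloride; 3 geranyl bromide [(2E)-1-bromo-3,7-dimethylocta-2,6-diene]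
Product: 5 6-[(5E)-6,10-dimethyl-2-oxoundeca-5,9-dien-3-yl]-2,2-dimethyl-4H-1,3-dioxin-4-one, via keto-dioxinone 4 (not isolated)
Conditions: LiN(SiMe3)2 (2 equiv), 1 (2 equiv), THF, −78 °C; 2 (1 equiv); then 3 (1 equiv), DMPU, −78 → 23 °C
Reagents that add atoms: acetyl chloride (compound 2), CC(=O)Cl; geranyl bromide (compound 3), CC(C)=CCC/C(C)=C/CBr
Why: Vinylogous Claisen γ-C-acylation of the lithium dienolate of 1 gives 4, which the second equivalent of dienolate deprotonates at once, and this stabilised enolate is C-alkylated by the allylic bromide (SN2, E alkene kept); the new CH centre (future C8) is racemic and is erased when ring A aromatises.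

**Step 2**
Reactants: 6 4-[(tert-butyldimethylsilyl)oxy]benzaldehyde; 7 1-(tert-butyldimethylsilyloxy)-1-methoxyethene
Product: 9 methyl (3S)-3-{4-[(tert-butyldimethylsilyl)oxy]phenyl}-3-hydroxypropanoate, via trichlorosilyl aldolate 8 (not isolated)
Conditions: SiCl4 (1.1 equiv), (S,S)-bisphosphoramide C51H52N6O2P2 {N,N'-dimethyl-N,N'-bis[(11bS)-3,5-dimethyl-4-oxido-3,5-dihydro-4H-dinaphtho[2,1-d:1',2'-f][1,3,2]diazaphosphepin-4-yl]pentane-1,5-diamine} (2 mol %), CH2Cl2, −78 °C; aq. NaHCO3
Reagents that add atoms: 1-(tert-butyldimethylsilyloxy)-1-methoxyethene (compound 7), C=C(OC)O[Si](C)(C)C(C)(C)C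
Why: Lewis-base-activated SiCl4 Mukaiyama aldol addition, in which the phosphoramide-bound trichlorosilyl cation binds the aldehyde and the S,S catalyst is expected to leave the Si face open to the acetate ketene acetal (taken as the mirror image of Re-face addition by the R,R catalyst, a sense recalled and not verified, to be confirmed on 9), which sets the future C2 as S.

**Step 3**
Reactants: 5 geranylated keto-dioxinone; 9 (S)-β-hydroxy ester
Product: 10 6-[(1S,8E)-1-{4-[(tert-butyldimethylsilyl)oxy]phenyl}-1-hydroxy-9,13-dimethyl-3,5-dioxotetradeca-8,12-dien-6-yl]-2,2-dimethyl-4H-1,3-dioxin-4-one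
Conditions: 5 (2.2 equiv), LiN(iPr)2 (4.4 equiv), THF, −78 → −40 °C; then lithium alkoxide of 9 (9 + LiN(iPr)2, 1 equiv), −78 → −20 °C; AcOH quench
Reagents that add atoms: none
Why: Claisen condensation of a β-dicarbonyl dianion at its terminal, more basic carbanion (C4a), with the β-alkoxide shielding the ester from enolisation and E1cB loss as in the Claisen chain extension of unprotected β-hydroxy esters, so the S carbinol centre is carried over untouched.

**Step 4**
Reactants: 10 acyclic (S)-δ-hydroxy-β-diketone–dioxinone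
Product: 14 sophoraflavanone A [(2S)-8-geranyl-5,7,4'-trihydroxyflavanone], via dihydropyranone-dioxinone 11 (not isolated), via acylketene 12 (not isolated), via 4'-O-TBS-sophoraflavanone A 13 (not isolated)
Conditions: CF3CO2H (20 mol %), PhMe (5 mM), 23 °C, 2 h; then 110 °C, slow distillation through 4 Å MS, 1 h; then Bu4NF/AcOH (1:1, 1.5 equiv), THF, 0 °C
Reagents that add atoms: none
Why: Proposed new method: trace acid first closes ring C by the known cyclodehydration of a δ-hydroxy-β-diketone to a 2,3-dihydro-4H-pyran-4-one (hemiketal at C8a, loss of water; the C2–O bond is never broken, so S is retained, and O1 is fixed on the carbon next to geranyl-bearing C8, which excludes the 6-geranyl isomer), water and acid are then distilled off and heating triggers the known retro-hetero-Diels–Alder loss of acetone from the dioxinone to give acylketene 12, whose enol tautomer is a dienylketene (O=C5=C6–C7(OH)=C8–C8a=C4a) that closes ring A by 6π electrocyclisation (equally, C-acylation of the nucleophilic α-carbon C4a of the vinylogous ester) and tautomerises to the phloroglucinol ring, no other nucleophile lying within six-ring reach of the ketene; the closest known reaction types are the final dienylketene electrocyclisation of the Danheiser benzannulation, the ketene-based aromatisation of diketo-dioxinones to resorcylates and the Claisen-type cyclisation of 3,5,7-triketo esters to acylphloroglucinols, and buffered fluoride finally frees the 4'-phenol without base-induced ring opening.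

**Compound list**
1 | 2,2,6-trimethyl-4H-1,3-dioxin-4-one | CC1=CC(=O)OC(C)(C)O1 | starting material
2 | acetyl chloride | CC(=O)Cl | starting material
3 | geranyl bromide, (2E)-1-bromo-3,7-dimethylocta-2,6-diene | CC(C)=CCC/C(C)=C/CBr | starting material
4 | 2,2-dimethyl-6-(2-oxopropyl)-4H-1,3-dioxin-4-one (in the flask as its lithium enolate) | CC(=O)CC1=CC(=O)OC(C)(C)O1 | intermediate
5 | 6-[(5E)-6,10-dimethyl-2-oxoundeca-5,9-dien-3-yl]-2,2-dimethyl-4H-1,3-dioxin-4-one (racemic at C8) | CC(=O)C(C/C=C(\C)CCC=C(C)C)C1=CC(=O)OC(C)(C)O1 | intermediate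
6 | 4-[(tert-butyldimethylsilyl)oxy]benzaldehyde | O=Cc1ccc(O[Si](C)(C)C(C)(C)C)cc1 | starting material
7 | 1-(tert-butyldimethylsilyloxy)-1-methoxyethene | C=C(OC)O[Si](C)(C)C(C)(C)C | starting material
8 | methyl (3S)-3-{4-[(tert-butyldimethylsilyl)oxy]phenyl}-3-[(trichlorosilyl)oxy]propanoate | COC(=O)C[C@H](O[Si](Cl)(Cl)Cl)c1ccc(O[Si](C)(C)C(C)(C)C)cc1 | intermediate
9 | methyl (3S)-3-{4-[(tert-butyldimethylsilyl)oxy]phenyl}-3-hydroxypropanoate | COC(=O)C[C@H](O)c1ccc(O[Si](C)(C)C(C)(C)C)cc1 | intermediate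
10 | 6-[(1S,8E)-1-{4-[(tert-butyldimethylsilyl)oxy]phenyl}-1-hydroxy-9,13-dimethyl-3,5-dioxotetradeca-8,12-dien-6-yl]-2,2-dimethyl-4H-1,3-dioxin-4-one (C8 epimers, enol tautomers) | CC1(C)OC(=O)C=C(O1)C(C/C=C(\C)CCC=C(C)C)C(=O)CC(=O)C[C@H](O)c1ccc(O[Si](C)(C)C(C)(C)C)cc1 | intermediate
11 | 6-{(3E)-1-[(2S)-2-{4-[(tert-butyldimethylsilyl)oxy]phenyl}-4-oxo-3,4-dihydro-2H-pyran-6-yl]-4,8-dimethylnona-3,7-dien-1-yl}-2,2-dimethyl-4H-1,3-dioxin-4-one (C8 epimers) | CC1(C)OC(=O)C=C(O1)C(C/C=C(\C)CCC=C(C)C)C1=CC(=O)C[C@@H](c2ccc(O[Si](C)(C)C(C)(C)C)cc2)O1 | intermediate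
12 | acylketene: (6E)-4-[(2S)-2-{4-[(tert-butyldimethylsilyl)oxy]phenyl}-4-oxo-3,4-dihydro-2H-pyran-6-yl]-7,11-dimethyldodeca-1,6,10-triene-1,3-dione | O=C=CC(=O)C(C/C=C(\C)CCC=C(C)C)C1=CC(=O)C[C@@H](c2ccc(O[Si](C)(C)C(C)(C)C)cc2)O1 | intermediate
13 | (2S)-2-{4-[(tert-butyldimethylsilyl)oxy]phenyl}-8-geranyl-5,7-dihydroxychroman-4-one | CC(C)=CCC/C(C)=C/Cc1c(O)cc(O)c2c1O[C@H](c1ccc(O[Si](C)(C)C(C)(C)C)cc1)CC2=O | intermediate
14 | sophoraflavanone A, (2S)-8-geranyl-5,7-dihydroxy-2-(4-hydroxyphenyl)chroman-4-one | CC(C)=CCC/C(C)=C/Cc1c(O)cc(O)c2c1O[C@H](c1ccc(O)cc1)CC2=O | target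

**Step count**
- Total step count: 4.
- Longest linear sequence: 3 (1 → 5 → 10 → 14). Step 2 is the side branch.

**Steps most likely to fail**

*Step 4 (two-ring cascade).*
- The ketene may be caught by residual water.
- Any 10 that has not yet closed ring C would give a 4-hydroxy-2-pyrone on heating.
- Acid could partly ionise the benzylic C2–O bond.
- The fallback sets out from 10 and comes back at 13. The sequence is stopped after the CF3CO2H stage and 11 is isolated. Compound 11 is heated in PhMe with MeOH (10 equiv), so that the ketene is trapped as the methyl β-keto ester F1. Ring A is then closed ionically instead of pericyclically, by a soft-enolisation Dieckmann-type C-acylation (MgBr2·OEt2, iPr2NEt, CH2Cl2, 0 °C) of the vinylogous-ester dienolate at C4a onto the ester. This gives 13, which is desilylated as before.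

*Step 3 (dianion Claisen on an unprotected hydroxy ester).*
- Proton transfer to the dianion, low conversion or retro-aldol may intervene.
- The fallback sets out from 9 (and uses 5) and comes back at 11. It makes the C4–C4a bond by aldol addition and oxidation instead of acylation.
- Compound 9 is silylated (Et3SiCl, imidazole) to the triethylsilyl ether F2. This is reduced with iBu2AlH at −78 °C to the aldehyde F3.
- The dianion of 5 adds to it to give the β-hydroxy ketone F4 as a diastereomer mixture. Dess–Martin periodinane then gives the silylated diketone F5.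
- F5 enters step 4 with wet CF3CO2H, where it loses the triethylsilyl group and cyclodehydrates to 11.

*Step 1 (one-pot acylation and alkylation).*
- The lithium enolate of 4 may alkylate sluggishly or twice.
- The fallback sets out from 1 and comes back at 5 with the order of bond formation reversed. The dienolate of 1 (LiN(iPr)2, THF/DMPU, −78 °C) is first γ-alkylated with 3 to the homogeranyl dioxinone F6. F6 is then deprotonated again at the same γ-carbon (LiN(iPr)2) and C-acylated with 2 to give 5.

**Further compounds**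
F1 | step 4 | methyl (6E)-4-[(2S)-2-{4-[(tert-butyldimethylsilyl)oxy]phenyl}-4-oxo-3,4-dihydro-2H-pyran-6-yl]-7,11-dimethyl-3-oxododeca-6,10-dienoate | COC(=O)CC(=O)C(C/C=C(\C)CCC=C(C)C)C1=CC(=O)C[C@@H](c2ccc(O[Si](C)(C)C(C)(C)C)cc2)O1
F2 | step 3 | methyl (3S)-3-{4-[(tert-butyldimethylsilyl)oxy]phenyl}-3-[(triethylsilyl)oxy]propanoate | COC(=O)C[C@H](O[Si](CC)(CC)CC)c1ccc(O[Si](C)(C)C(C)(C)C)cc1
F3 | step 3 | (3S)-3-{4-[(tert-butyldimethylsilyl)oxy]phenyl}-3-[(triethylsilyl)oxy]propanal | O=CC[C@H](O[Si](CC)(CC)CC)c1ccc(O[Si](C)(C)C(C)(C)C)cc1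
F4 | step 3 | 6-[(1S,8E)-1-{4-[(tert-butyldimethylsilyl)oxy]phenyl}-3-hydroxy-9,13-dimethyl-5-oxo-1-[(triethylsilyl)oxy]tetradeca-8,12-dien-6-yl]-2,2-dimethyl-4H-1,3-dioxin-4-one | CC1(C)OC(=O)C=C(O1)C(C/C=C(\C)CCC=C(C)C)C(=O)CC(O)C[C@H](O[Si](CC)(CC)CC)c1ccc(O[Si](C)(C)C(C)(C)C)cc1
F5 | step 3 | O-triethylsilyl ether of 10 | CC1(C)OC(=O)C=C(O1)C(C/C=C(\C)CCC=C(C)C)C(=O)CC(=O)C[C@H](O[Si](CC)(CC)CC)c1ccc(O[Si](C)(C)C(C)(C)C)cc1
F6 | step 1 | 6-[(3E)-4,8-dimethylnona-3,7-dien-1-yl]-2,2-dimethyl-4H-1,3-dioxin-4-one | CC1(C)OC(=O)C=C(CC/C=C(\C)CCC=C(C)C)O1
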